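Late in Monday's run, where starting material and partner make target over free catalyst, the target barely climbed, and that late slope is what to watch.

| setting | Monday's | Thursday's | Wednesday's |
|---|---|---|---|
| starting material | 0.150 M | 0.150 M | 0.0750 M |
| partner | 0.120 M | 0.120 M | 0.0450 M |
| free catalyst | 0.00750 M | 0.0110 M | 0.00750 M |
| time |  |  | 38 h |

- Monday's run (time / h: [target] / M): 1.5: 0.0059; 2.6: 0.0108; 4.4: 0.0179; 7.6: 0.0260; 13: 0.0353; 22: 0.0421; 38: 0.0459
- Thursday's run (time / h: [target] / M): 1.5: 0.0089; 2.6: 0.0159; 4.4: 0.0248; 7.6: 0.0355; 13: 0.0479; 22: 0.0542; 38: 0.0575

(standard deviation of a reading: 4 × 10⁻⁴ M)

1. the power of [free catalyst] that the first rate follows, about the charge of the Monday's run; measure it at two percent of starting material made into target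
2. target in the Wednesday's run at 38 h, as a share of the starting material charged

- Overall: starting material + partner -> target, with free catalyst as catalyst.
- Constant volume, constant temperature.
- The analysis sees a species whether free or bound.
- An order is taken over about fifteen percent of the charge, up and down.

I read Monday's first rate as the average up to the first reading, 0.00393 M h⁻¹, and between the last two readings the rate averaged 2.38 × 10⁻⁴ M h⁻¹, a fall by a factor of 16.6. Making that target uses up both charges, and taken as first order in each, this accounts for a factor of 2.33, so a further factor of 7.10 remains, and on this reckoning something else slows Monday's run as well. To carry that accumulated slowing forward I used the reach, the last reading of target divided by the first rate, which is the time that amount of target takes at the first rate. Monday's reach was 11.7 h and Thursday's was 9.69 h. The first rates of the two runs gave a catalyst order of 1.07 as a reading.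

For Wednesday's run I kept Monday's reach and scaled the first rate by the two charges, taken as first order in each, a factor of 0.188, which gave 11.5% as my own estimate. The forecast said order 1 and 23%, above my figure, stepping forward by hand and “Assuming first order in starting material and partner”.

The simulation gave an order of 0.92 about Monday's charge and, for Wednesday's run, 32.3%, which is 9.3 percentage points above the forecast.

    free catalyst + starting material → catalyst-substrate complex (7.884 M⁻¹ h⁻¹)
    catalyst-substrate complex + partner → target + free catalyst (19.22 M⁻¹ h⁻¹)
    catalyst-substrate complex → spent catalyst + starting material (0.07200 h⁻¹)
    2 partner → lost reagent (0.7884 M⁻¹ h⁻¹)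

At Monday's reach, that Wednesday target asks a first rate of 0.00208 M h⁻¹, which is 0.529 of Monday's first rate, against the 0.188 I had scaled by. Within Wednesday's run, the pairing of partner into lost reagent cost target: the same run without that step gave 45.8% against 32.3%. At that same first rate, the target of the run without the step corresponds to a reach of 16.5 h.

(The data were generated by integration with made-up constants, noise included.)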